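**Plan**
- Retrosynthesis: the dihydrofuran is cut at C3–C3a and at O1–C2 (benzofuran numbering), giving the C12 acyl-trione norflavesone and a C10 (2S,3R)-2,3-epoxygeranyl iodide. The trione goes back to phloroglucinol, isobutyryl chloride and two methyl groups; the epoxy iodide goes back to geraniol.
- Enabling feature: C3a is the only ring carbon of the enolised cyclohexanetrione that bears H, and it sits 1,3 to the enol oxygen on C7a. In the side chain, O1–C2 is vicinal to the tertiary C–OH, which is the pattern left by SN2 opening of a trisubstituted epoxide. The unit CH2(3)–CH(2)–C(OH)Me is therefore a 1-iodo-2,3-epoxide in disguise.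
- Forward: the cyclohexanetrione ring is finished first (Friedel–Crafts acylation, dearomatising gem-dimethylation). Geraniol is epoxidised and iodinated in parallel. The two fragments are then joined and the dihydrofuran ring is closed last, in one flask.
- Stereochemistry: both centres come from one Sharpless epoxidation with D-(−)-diethyl tartrate. The carbinol carbon keeps its epoxide configuration (R); the O–CH carbon is inverted in the ring closure (R to S).

Key step: step 5

Remark: compounds 4, 8 and 9 are enolised triones and exist as tautomer mixtures. Each is drawn as one tautomer; 9 is drawn as the hydrogen-bonded exocyclic enol of the target SMILES.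

Step 1
Reactants: 1 phloroglucinol; 2 isobutyryl chloride
Product: 3 2-methyl-1-(2,4,6-trihydroxyphenyl)propan-1-one
Conditions: AlCl3 (4 equiv), CH2Cl2/PhNO2, 0 °C to 40 °C; aq. HCl work-up
Reagents that add atoms: none
Why: Friedel–Crafts C-acylation of the strongly activated ring should stop at the mono-ketone because the chelated aryl ketone deactivates the ring; no stereocentre is formed.

Step 2
Reactants: 3 2-methyl-1-(2,4,6-trihydroxyphenyl)propan-1-one
Product: 4 norflavesone, 3,5-dihydroxy-6,6-dimethyl-2-(2-methylpropanoyl)cyclohexa-2,4-dien-1-one
Conditions: NaOMe (3 equiv), MeI (2.2 equiv), MeOH, 0 °C to rt; 1 M HCl work-up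
Reagents that add atoms: iodomethane (MeI), CI
Why: Dearomatising gem-dimethylation: in methanol the phloroglucinolate should be methylated on ring carbon by the soft iodide, and the second methyl should enter the same carbon because this gives the stabilised enolised β-triketone; the two free ring positions of 3 are equivalent and no stereocentre is formed.

Step 3
Reactants: 5 geraniol
Product: 6 (2R,3R)-2,3-epoxygeraniol, [(2R,3R)-3-methyl-3-(4-methylpent-3-en-1-yl)oxiran-2-yl]methanol
Conditions: Ti(OiPr)4 (5 mol%), D-(−)-diethyl tartrate (7 mol%), t-BuOOH (1.5 equiv, anhydrous), 4 Å molecular sieves, CH2Cl2, −20 °C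
Reagents that add atoms: tert-butyl hydroperoxide, CC(C)(C)OO
Why: Sharpless asymmetric epoxidation: the allylic hydroxyl binds the titanium tartrate complex, so only the 2,3-alkene is epoxidised, and the D-(−)-tartrate ligand should direct oxygen to the face that gives the (2R,3R) epoxide, setting both stereocentres of the route.

Step 4
Reactants: 6 (2R,3R)-2,3-epoxygeraniol
Product: 7 (2R,3S)-3-(iodomethyl)-2-methyl-2-(4-methylpent-3-en-1-yl)oxirane
Conditions: PPh3 (1.3 equiv), imidazole (2 equiv), I2 (1.3 equiv), CH2Cl2, 0 °C, dark; used at once
Reagents that add atoms: iodine, [I][I]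
Why: Appel-type iodination of the primary alcohol goes through the alkoxyphosphonium salt and SN2 displacement at CH2, so the epoxide centres are untouched (the CH descriptor changes from R to S only because CH2I outranks the ring carbon).

Step 5
Reactants: 4 norflavesone; 7 (2R,3S)-3-(iodomethyl)-2-methyl-2-(4-methylpent-3-en-1-yl)oxirane
Product: 9 (2S,7Z)-2-[(2R)-2-hydroxy-6-methylhept-5-en-2-yl]-7-(1-hydroxy-2-methylpropylidene)-5,5-dimethyl-2,3-dihydro-1-benzofuran-4,6(5H,7H)-dione (target), via C-alkylated epoxy trione 8 (not isolated)
Conditions: KOtBu (2.0 equiv), t-BuOH/THF (1:1), 0 °C to rt, then 60 °C; 1 M HCl work-up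
Reagents that add atoms: none
Why: Proposed new method: the dipotassium dianion of 4 has one unsubstituted nucleophilic ring carbon (the CH between two carbonyls), which should displace the primary iodide of 7 by SN2 to give 8 as its monoanion, and on warming the enolate oxygen of 8 that lies between the acyl-bearing carbon and the alkylated carbon should open the epoxide at its CH carbon; the closest known reaction types are the C-alkylation of this same ring by MeI or allylic halides in protic medium and the base-mediated cyclisation of ortho-(2,3-epoxyalkyl)phenols to 2-(1-hydroxyalkyl)dihydrobenzofurans, which have not been run as one alkylative [3+2] annulation on an acyl-cyclohexanetrione. The dihydrofuran ring closes by intramolecular SN2 O-alkylation in the 5-exo-tet mode. The O–CH stereocentre is set by inversion at the (R)-configured epoxide CH (giving S), and the tertiary carbinol keeps the (R) configuration of the epoxide carbon whose C–O bond stays intact, so both centres are relayed from step 3. The step needs C- over O-alkylation (soft iodide, hydrogen-bonding tert-butanol, potassium counter-ion), exo over endo opening (a basic medium free of Lewis acid directs attack to the less substituted epoxide carbon) and closure through the oxygen next to the acyl-bearing carbon instead of the one next to CMe2 (with exactly two equivalents of base 8 is left as a monoanion whose charge sits mainly in the more acidic acyl-triketonate unit, which holds only the required oxygen within reach of the epoxide).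

**Compound list**
1 | phloroglucinol (benzene-1,3,5-triol) | Oc1cc(O)cc(O)c1 | starting material
2 | isobutyryl chloride (2-methylpropanoyl chloride) | CC(C)C(Cl)=O | starting material
3 | 2-methyl-1-(2,4,6-trihydroxyphenyl)propan-1-one | CC(C)C(=O)c1c(O)cc(O)cc1O | intermediate
4 | norflavesone, 3,5-dihydroxy-6,6-dimethyl-2-(2-methylpropanoyl)cyclohexa-2,4-dien-1-one (dienol tautomer of 2-isobutyryl-4,4-dimethylcyclohexane-1,3,5-trione) | CC(C)C(=O)C1=C(O)C=C(O)C(C)(C)C1=O | intermediate
5 | geraniol, (2E)-3,7-dimethylocta-2,6-dien-1-ol | CC(C)=CCC/C(C)=C/CO | starting material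
6 | (2R,3R)-2,3-epoxygeraniol, [(2R,3R)-3-methyl-3-(4-methylpent-3-en-1-yl)oxiran-2-yl]methanol | OC[C@H]1O[C@]1(C)CCC=C(C)C | intermediate
7 | (2R,3S)-3-(iodomethyl)-2-methyl-2-(4-methylpent-3-en-1-yl)oxirane | IC[C@H]1O[C@]1(C)CCC=C(C)C | intermediate
8 | 3,5-dihydroxy-6,6-dimethyl-4-{[(2R,3R)-3-methyl-3-(4-methylpent-3-en-1-yl)oxiran-2-yl]methyl}-2-(2-methylpropanoyl)cyclohexa-2,4-dien-1-one (formed as its potassium salt, not isolated) | CC(C)C(=O)C1=C(O)C(C[C@H]2O[C@]2(C)CCC=C(C)C)=C(O)C(C)(C)C1=O | intermediate
9 | (2S,7Z)-2-[(2R)-2-hydroxy-6-methylhept-5-en-2-yl]-7-(1-hydroxy-2-methylpropylidene)-5,5-dimethyl-2,3-dihydro-1-benzofuran-4,6(5H,7H)-dione | CC(C)=CCC[C@@](C)(O)[C@@H]1CC2=C(O1)/C(=C(/O)C(C)C)C(=O)C(C)(C)C2=O | target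

Total step count: 5. Longest linear sequence: 3 steps (steps 1, 2, 5 or steps 3, 4, 5).

**Steps most likely to fail**

1. Step 5 (proposed new method). The ambident dianion may be alkylated on oxygen instead of carbon. The enolate may attack iodine, which would fragment the epoxy iodide to a linalool-type alkoxide. The ring may also close through the enol oxygen next to CMe2, or by endo opening. The fallback uses known chemistry, sets out from 6 and 4, and returns at 8. Oxidation of 6 with Dess–Martin periodinane (NaHCO3, CH2Cl2) gives (2S,3R)-3-methyl-3-(4-methylpent-3-en-1-yl)oxirane-2-carbaldehyde F1. Organocatalytic reductive alkylation of 4 with F1 (Knoevenagel condensation, then transfer hydrogenation by Hantzsch ester, L-proline cat., CH2Cl2, rt) forms the C–CH2 bond at carbon only and gives 8, which is isolated this time. Base-mediated 5-exo epoxide opening of the monopotassium salt of 8 (K2CO3, MeOH, 40 °C) then gives 9.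

2. Step 2. Incomplete C-methylation, over-methylation at the remaining ring CH and competing O-methylation may give a mixture that is hard to separate. The fallback installs the acyl group after the gem-dimethyl ring is built; it sets out from 2 and returns at 4. Purchased methyl 2,2-dimethyl-3-oxobutanoate F2 is enolised at its only enolisable position (LiN(iPr)2, THF, −78 °C) and C-acylated with 1-acetylbenzotriazole to methyl 2,2-dimethyl-3,5-dioxohexanoate F3. The diketone dianion of F3 (LiN(iPr)2, 2.2 equiv, THF, −78 °C to 0 °C) closes onto the ester in a Dieckmann-type Claisen cyclisation to filicinic acid, 3,5-dihydroxy-4,4-dimethylcyclohexa-2,5-dien-1-one F4. Friedel–Crafts C-acylation of F4 with 2 (AlCl3, PhNO2) at one of its two equivalent CH positions gives 4.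

3. Step 4. Iodide may open the epoxide, the phosphine may cause deoxygenative fragmentation towards linalool, and the light-sensitive epoxy iodide may decompose on isolation. The fallback avoids halide and phosphine; it sets out from 6 and returns at 9. Sulfonylation of 6 (TsCl, Et3N, cat. DMAP, CH2Cl2, 0 °C) gives [(2R,3R)-3-methyl-3-(4-methylpent-3-en-1-yl)oxiran-2-yl]methyl 4-methylbenzenesulfonate F5. F5 takes the place of 7 as the bis-electrophile in the annulation of step 5 and leads through 8 to 9.

**Further compounds**
F1 | step 5 | (2S,3R)-3-methyl-3-(4-methylpent-3-en-1-yl)oxirane-2-carbaldehyde | O=C[C@H]1O[C@]1(C)CCC=C(C)C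
F2 | step 2 | methyl 2,2-dimethyl-3-oxobutanoate (bought) | CC(=O)C(C)(C)C(=O)OC
F3 | step 2 | methyl 2,2-dimethyl-3,5-dioxohexanoate | CC(=O)CC(=O)C(C)(C)C(=O)OC
F4 | step 2 | filicinic acid, 3,5-dihydroxy-4,4-dimethylcyclohexa-2,5-dien-1-one | O=C1C=C(O)C(C)(C)C(O)=C1
F5 | step 4 | [(2R,3R)-3-methyl-3-(4-methylpent-3-en-1-yl)oxiran-2-yl]methyl 4-methylbenzenesulfonate | Cc1ccc(cc1)S(=O)(=O)OC[C@H]1O[C@]1(C)CCC=C(C)C
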